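**Retrosynthetic overview**

1. Target 20 ← bis-silyl ether 19 by acidic fluoride in the last step; the labile hemiketal carbon C2 is carried as a TBS ketal until then.
2. 19 ← one-flask double Negishi coupling at side-chain C3′: gem-dichloroalkene 8 + the alkylzinc from iodide 16 (makes C3′–C4′) + Me2Zn (makes C3′–CH3). Enabling feature: in the C2′=C3′ alkene, C3′ carries two carbon groups (CH3 and C4′H2) while C2′ carries H and the C1′H2 attached to quaternary ring carbon C2, so C3′ maps onto a CCl2 terminus whose two chlorides differ only in being cis or trans to C1′.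
3. 8 ← dearomatising asymmetric Rubottom oxidation of the furan ring of 3-siloxybenzofuran 6 (sets C2) ← benzofuranone 5.
4. Ring order: the benzene ring is bought in 1; the furanone ring is closed in step 3 (O1–C2, phenoxide SN2), aromatised in step 4 and dearomatised in step 5; C1′–C3′ come from 1,1,3-trichloropropene 2.
5. 16 ← carbonylative Stille union of vinyl iodide 11, CO (C8′) and vinylstannane 14, then OH → I.

Key step: step 11

Assumption: the C2 hemiketal is taken as configurationally stable only as its silyl ketal or, once free, under neutral to weakly acidic conditions, because the ring-opened α-diketone is achiral; it is therefore released last and never exposed to base.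

**Route**

Step 1
Reactants: 1 1-(2-hydroxy-6-methylphenyl)ethan-1-one; 2 1,1,3-trichloroprop-1-ene
Product: 3 5,5-dichloro-1-(2-hydroxy-6-methylphenyl)pent-4-en-1-one
Conditions: LDA (2.2 equiv), THF, −78 → 0 °C; then 2 (0.9 equiv), DMPU, −78 → −20 °C; aq NH4Cl
Reagents that add atoms: none
Why: Enolate alkylation of the phenoxide–enolate dianion, in which the more basic enolate carbon displaces the sp3 chloride of 2 by SN2 while the vinylic chlorides are inert and the lithium phenoxide is too poor a nucleophile to be O-alkylated.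

Step 2
Reactants: 3 5,5-dichloro-1-(2-hydroxy-6-methylphenyl)pent-4-en-1-one
Product: 4 2-bromo-5,5-dichloro-1-(2-hydroxy-6-methylphenyl)pent-4-en-1-one (racemic)
Conditions: CuBr2 (2.1 equiv), EtOAc/CHCl3 (1:1), reflux
Reagents that add atoms: copper(II) bromide, Br[Cu]Br
Why: α-Bromination of an aryl alkyl ketone with CuBr2 through the copper enolate; C2 is the only enolisable position, and the electron-poor dichloroalkene and the acyl-deactivated phenol ring should not be brominated.

Step 3
Reactants: 4 2-bromo-5,5-dichloro-1-(2-hydroxy-6-methylphenyl)pent-4-en-1-one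
Product: 5 2-(3,3-dichloroprop-2-en-1-yl)-4-methyl-1-benzofuran-3(2H)-one (racemic)
Conditions: NaOAc (3 equiv), EtOH, 0 °C → rt
Reagents that add atoms: none
Why: Intramolecular Williamson etherification (5-exo-tet SN2 of the phenoxide on the α-bromo ketone), the standard closure of benzofuran-3(2H)-ones; the C2 centre formed here is racemic and is erased in step 4.

Step 4
Reactants: 5 2-(3,3-dichloroprop-2-en-1-yl)-4-methyl-1-benzofuran-3(2H)-one
Product: 6 tert-butyl{[2-(3,3-dichloroprop-2-en-1-yl)-4-methyl-1-benzofuran-3-yl]oxy}dimethylsilane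
Conditions: TBSOTf (1.2 equiv), Et3N (1.5 equiv), CH2Cl2, 0 °C
Reagents that add atoms: tert-butyldimethylsilyl trifluoromethanesulfonate, CC(C)(C)[Si](C)(C)OS(=O)(=O)C(F)(F)F
Why: Silyl enol ether formation by soft enolisation and O-silylation, driven by aromatisation to the benzofuran; it gives one planar tetrasubstituted enol ether with no E/Z issue.

Step 5
Reactants: 6 tert-butyl{[2-(3,3-dichloroprop-2-en-1-yl)-4-methyl-1-benzofuran-3-yl]oxy}dimethylsilane
Product: 8 (2S)-2-{[tert-butyl(dimethyl)silyl]oxy}-2-(3,3-dichloroprop-2-en-1-yl)-4-methyl-1-benzofuran-3(2H)-one, via siloxy oxirane 7 (not isolated)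
Conditions: L-fructose-derived enantiomer of the Shi ketone (30 mol%), Oxone (1.4 equiv), K2CO3, Bu4NHSO4 (cat.), aq Na2B4O7/Na2EDTA buffer, MeCN/dimethoxymethane, −10 °C; extraction without delay
Reagents that add atoms: Oxone (potassium peroxymonosulfate), [K+].[O-]S(=O)(=O)OO
Why: Shi asymmetric epoxidation of a silyl enol ether merged with the Rubottom 1,4-silyl shift, a dearomatising oxidation of the furan ring: the chiral dioxirane should attack C2=C3 through the spiro transition state with the substituent-free ring oxygen O1 in the slot normally taken by the olefinic hydrogen, which by analogy with 1-arylcycloalkenes predicts the S-configured ketal from the L-configured ketone; oxirane 7 then opens at C3 to the siloxycarbenium ion and TBS migrates to the new oxygen, so the C2–O bond made in the epoxidation is never broken, and the electron-poor dichloroalkene is not touched.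

Step 6
Reactants: 9 pent-3-yn-1-ol
Product: 11 (E)-4-iodopent-3-en-1-ol, via alkenylzirconocene 10 (not isolated)
Conditions: Cp2Zr(H)Cl (2.5 equiv), THF, rt → 40 °C; then I2 (1.2 equiv), THF, 0 °C
Reagents that add atoms: iodine, II
Why: Hydrozirconation–iodination: syn addition of Zr–H, equilibration under excess Schwartz reagent to place zirconium on the less hindered methyl-bearing carbon, and iodinolysis with retention should fix the E geometry (CH2 cis to CH3).

Step 7
Reactants: 12 2-methylbut-3-yn-2-ol
Product: 13 triethyl[(2-methylbut-3-yn-2-yl)oxy]silane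
Conditions: TESOTf (1.1 equiv), 2,6-lutidine (1.5 equiv), CH2Cl2, 0 °C
Reagents that add atoms: triethylsilyl trifluoromethanesulfonate, CC[Si](CC)(CC)OS(=O)(=O)C(F)(F)F
Why: Silyl ether formation with the reactive triflate, needed for a tertiary alcohol; the TES group later keeps this hydroxyl from quenching the organozinc.

Step 8
Reactants: 13 triethyl[(2-methylbut-3-yn-2-yl)oxy]silane
Product: 14 triethyl{[(3E)-2-methyl-4-(tributylstannyl)but-3-en-2-yl]oxy}silane
Conditions: Bu3SnH (1.1 equiv), PdCl2(PPh3)2 (2 mol%), THF, 0 °C → rt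
Reagents that add atoms: tributyltin hydride, CCCC[SnH](CCCC)CCCC
Why: Palladium-catalysed hydrostannation of a terminal alkyne; the bulky quaternary propargylic carbon directs tin to the terminal carbon and syn addition gives the E-vinylstannane.

Step 9
Reactants: 11 (E)-4-iodopent-3-en-1-ol; 14 triethyl{[(3E)-2-methyl-4-(tributylstannyl)but-3-en-2-yl]oxy}silane
Product: 15 (3E,6E)-9-hydroxy-2,6-dimethyl-2-[(triethylsilyl)oxy]nona-3,6-dien-5-one
Conditions: Pd(PPh3)4 (5 mol%), CO (3 bar), THF, 50 °C
Reagents that add atoms: carbon monoxide, [C-]#[O+]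
Why: Carbonylative Stille coupling (oxidative addition to the vinyl iodide, CO insertion, transmetalation and reductive elimination) gives the cross-conjugated dienone with both alkene geometries retained; without added base the primary hydroxyl should not intercept the acylpalladium, and the E alkene rules out lactonisation.

Step 10
Reactants: 15 (3E,6E)-9-hydroxy-2,6-dimethyl-2-[(triethylsilyl)oxy]nona-3,6-dien-5-one
Product: 16 (3E,6E)-9-iodo-2,6-dimethyl-2-[(triethylsilyl)oxy]nona-3,6-dien-5-one
Conditions: I2 (1.2 equiv), PPh3 (1.2 equiv), imidazole (1.5 equiv), CH2Cl2, 0 °C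
Reagents that add atoms: iodine, II
Why: Appel-type iodination (SN2 displacement of the alkoxyphosphonium by iodide) of the only free, primary hydroxyl under buffered conditions that spare the dienone and the tertiary silyl ether.

Step 11
Reactants: 8 (2S)-2-{[tert-butyl(dimethyl)silyl]oxy}-2-(3,3-dichloroprop-2-en-1-yl)-4-methyl-1-benzofuran-3(2H)-one; 16 (3E,6E)-9-iodo-2,6-dimethyl-2-[(triethylsilyl)oxy]nona-3,6-dien-5-one
Product: 19 (2S)-2-{[tert-butyl(dimethyl)silyl]oxy}-2-{(2E,6E,9E)-3,7,11-trimethyl-8-oxo-11-[(triethylsilyl)oxy]dodeca-2,6,9-trien-1-yl}-4-methyl-1-benzofuran-3(2H)-one, via alkylzinc iodide 17 (not isolated), via (Z)-chloroalkene 18 (not isolated)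
Conditions: (i) 16 (1.25 equiv), Zn dust (activated with 1,2-dibromoethane/TMSCl), LiCl, THF, 25 °C; (ii) 8 (1.0 equiv), PdCl2(DPEphos) (5 mol%), THF/DMF, 25 → 45 °C; (iii) same flask, Me2Zn (2.5 equiv), Pd(P-t-Bu3)2 (5 mol%), 50 °C
Reagents that add atoms: dimethylzinc, C[Zn]C
Why: Negishi coupling run twice on one carbon, following the known trans-selective monoalkylation of 1,1-dichloro-1-alkenes with alkylzincs and stereoretentive substitution of the remaining chloride: Pd(0) inserts first into the C3′–Cl bond trans to the C1′ methylene, the less hindered of the two and activated by the geminal chlorine, and transmetalation with primary alkylzinc 17 and reductive elimination from the wide-bite-angle DPEphos complex give (Z)-chloroalkene 18. The remaining C–Cl bond, cis to C1′, is then opened by the more electron-rich Pd(P-t-Bu3)2 catalyst and methylated by Me2Zn with retention, so C4′ ends trans and CH3 cis to C1′, which is the 2′E alkene. No ring is closed and no sp3 stereocentre is made; the new stereogenic element is the C2′=C3′ double bond, controlled by the order of the two oxidative additions and by stereoretentive transmetalation and reductive elimination. The step needs mono- over bis-alkylation, trans over cis substitution and retention in the methylation; these should be secured by the reactivity gap between the CCl2 group and the monochloroalkene, by the steric bias of the neopentyl-like C1′H2–C2 substituent, and by the bulky monophosphine that suppresses isomerisation of the alkenylpalladium. Organozinc reagents should leave the aryl ketone, the dienone, both silyl ethers and the non-enolisable quaternary C2 untouched, so the dienone chain can be brought in complete.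

Step 12
Reactants: 19 (2S)-2-{[tert-butyl(dimethyl)silyl]oxy}-2-{(2E,6E,9E)-3,7,11-trimethyl-8-oxo-11-[(triethylsilyl)oxy]dodeca-2,6,9-trien-1-yl}-4-methyl-1-benzofuran-3(2H)-one
Product: 20 (2R)-2-hydroxy-2-[(2E,6E,9E)-11-hydroxy-3,7,11-trimethyl-8-oxododeca-2,6,9-trien-1-yl]-4-methyl-1-benzofuran-3(2H)-one
Conditions: HF·pyridine, pyridine, THF, 0 °C → rt; quench into pH 7 phosphate buffer at 0 °C
Reagents that add atoms: none
Why: Fluoride-mediated desilylation under acidic buffering cleaves both Si–O bonds at silicon, so the C2–O bond is never broken and no hemiketal alkoxide persists, which should keep the ring closed and the configuration intact (the descriptor changes from S to R only because OSi outranks OAr whereas OH does not).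

**Compound list**

1 | 1-(2-hydroxy-6-methylphenyl)ethan-1-one | CC(=O)c1c(C)cccc1O | starting material
2 | 1,1,3-trichloroprop-1-ene | ClCC=C(Cl)Cl | starting material
3 | 5,5-dichloro-1-(2-hydroxy-6-methylphenyl)pent-4-en-1-one | O=C(CCC=C(Cl)Cl)c1c(C)cccc1O | intermediate
4 | 2-bromo-5,5-dichloro-1-(2-hydroxy-6-methylphenyl)pent-4-en-1-one (racemic) | O=C(C(Br)CC=C(Cl)Cl)c1c(C)cccc1O | intermediate
5 | 2-(3,3-dichloroprop-2-en-1-yl)-4-methyl-1-benzofuran-3(2H)-one (racemic) | Cc1cccc2OC(CC=C(Cl)Cl)C(=O)c12 | intermediate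
6 | tert-butyl{[2-(3,3-dichloroprop-2-en-1-yl)-4-methyl-1-benzofuran-3-yl]oxy}dimethylsilane | Cc1cccc2oc(CC=C(Cl)Cl)c(O[Si](C)(C)C(C)(C)C)c12 | intermediate
7 | 6b-{[tert-butyl(dimethyl)silyl]oxy}-1a-(3,3-dichloroprop-2-en-1-yl)-6-methyl-1a,6b-dihydrooxireno[2,3-b][1]benzofuran, cis-fused, oxirane oxygen on the face that becomes C2–O of 8 (not isolated) | ClC(Cl)=CC[C@]12O[C@@]1(O[Si](C)(C)C(C)(C)C)c1c(C)cccc1O2 | intermediate
8 | (2S)-2-{[tert-butyl(dimethyl)silyl]oxy}-2-(3,3-dichloroprop-2-en-1-yl)-4-methyl-1-benzofuran-3(2H)-one | ClC(Cl)=CC[C@@]1(O[Si](C)(C)C(C)(C)C)Oc2cccc(C)c2C1=O | intermediate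
9 | pent-3-yn-1-ol | CC#CCCO | starting material
10 | (E)-alkenylzirconocene chloride of pent-3-yn-1-ol, zirconium on C4 and the hydroxyl as its zirconocene alkoxide (not isolated) | C/C(=C\CCO[Zr](Cl)(C1C=CC=C1)C1C=CC=C1)[Zr](Cl)(C1C=CC=C1)C1C=CC=C1 | intermediate
11 | (E)-4-iodopent-3-en-1-ol | C/C(I)=C\CCO | intermediate
12 | 2-methylbut-3-yn-2-ol | CC(C)(O)C#C | starting material
13 | triethyl[(2-methylbut-3-yn-2-yl)oxy]silane | CC(C)(O[Si](CC)(CC)CC)C#C | intermediate
14 | triethyl{[(3E)-2-methyl-4-(tributylstannyl)but-3-en-2-yl]oxy}silane | CCCC[Sn](CCCC)(CCCC)/C=C/C(C)(C)O[Si](CC)(CC)CC | intermediate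
15 | (3E,6E)-9-hydroxy-2,6-dimethyl-2-[(triethylsilyl)oxy]nona-3,6-dien-5-one | OCC/C=C(\C)C(=O)/C=C/C(C)(C)O[Si](CC)(CC)CC | intermediate
16 | (3E,6E)-9-iodo-2,6-dimethyl-2-[(triethylsilyl)oxy]nona-3,6-dien-5-one | ICC/C=C(\C)C(=O)/C=C/C(C)(C)O[Si](CC)(CC)CC | intermediate
17 | {(3E,6E)-4,8-dimethyl-5-oxo-8-[(triethylsilyl)oxy]nona-3,6-dien-1-yl}zinc iodide (not isolated) | I[Zn]CC/C=C(\C)C(=O)/C=C/C(C)(C)O[Si](CC)(CC)CC | intermediate
18 | (2S)-2-{[tert-butyl(dimethyl)silyl]oxy}-2-{(2Z,6E,9E)-3-chloro-7,11-dimethyl-8-oxo-11-[(triethylsilyl)oxy]dodeca-2,6,9-trien-1-yl}-4-methyl-1-benzofuran-3(2H)-one (not isolated) | Cl/C(=C\C[C@@]1(O[Si](C)(C)C(C)(C)C)Oc2cccc(C)c2C1=O)CC/C=C(\C)C(=O)/C=C/C(C)(C)O[Si](CC)(CC)CC | intermediate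
19 | (2S)-2-{[tert-butyl(dimethyl)silyl]oxy}-2-{(2E,6E,9E)-3,7,11-trimethyl-8-oxo-11-[(triethylsilyl)oxy]dodeca-2,6,9-trien-1-yl}-4-methyl-1-benzofuran-3(2H)-one | C/C(=C\C[C@@]1(O[Si](C)(C)C(C)(C)C)Oc2cccc(C)c2C1=O)CC/C=C(\C)C(=O)/C=C/C(C)(C)O[Si](CC)(CC)CC | intermediate
20 | (2R)-2-hydroxy-2-[(2E,6E,9E)-11-hydroxy-3,7,11-trimethyl-8-oxododeca-2,6,9-trien-1-yl]-4-methyl-1-benzofuran-3(2H)-one | C/C(=C\C[C@@]1(O)Oc2cccc(C)c2C1=O)CC/C=C(\C)C(=O)/C=C/C(C)(C)O | target

**Step count and risks**

Total step count: 12. Longest linear sequence: 7 steps (steps 1–5, 11, 12).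

Steps most likely to fail:

Step 5. The chiral dioxirane may discriminate poorly between the faces of a tetrasubstituted heteroaromatic enol ether. The silyl group may also be lost under the basic aqueous conditions, after which the free hemiketal would lose configuration through ring–chain tautomerism. If only the sense of induction were opposite to the prediction, the D-fructose-derived ketone would be used instead. The fallback sets out from 6: anhydrous Rubottom oxidation with mCPBA (NaHCO3, CH2Cl2, −20 °C) would give racemic 2-{[tert-butyl(dimethyl)silyl]oxy}-2-(3,3-dichloroprop-2-en-1-yl)-4-methyl-1-benzofuran-3(2H)-one F1, a configurationally stable ketal. Its enantiomers would be separated by preparative chromatography on a chiral stationary phase, and the S enantiomer comes back to the route as 8.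

Step 11. Zinc insertion next to the cross-conjugated dienone may be accompanied by reduction or self-addition of the organozinc, and the first coupling may lose trans-selectivity or run on to bis-alkylation. The fallback sets out from 16 and moves the chain to the carbinol oxidation level and to boron. Luche reduction (NaBH4, CeCl3·7H2O, MeOH, −78 °C) would give (3E,6E)-9-iodo-2,6-dimethyl-2-[(triethylsilyl)oxy]nona-3,6-dien-5-ol F2 as a C5 epimer mixture whose centre is erased later. Deprotonation with MeLi, iodine–lithium exchange with t-BuLi (Et2O, −78 °C) and capture with B-methoxy-9-BBN would give the dilithium alkoxide B-methoxy-9-BBN borinate of that chain F3. This would be coupled directly with 8 in a B-alkyl Suzuki–Miyaura reaction (Pd2(dba)3, Xantphos, K3PO4, THF/DMF, 60 °C), which is likewise trans-selective on 1,1-dichloroalkenes, to give (2S)-2-{[tert-butyl(dimethyl)silyl]oxy}-2-{(2Z,6E,9E)-3-chloro-8-hydroxy-7,11-dimethyl-11-[(triethylsilyl)oxy]dodeca-2,6,9-trien-1-yl}-4-methyl-1-benzofuran-3(2H)-one F4. Methylation as in step 11 (Me2Zn, Pd(P-t-Bu3)2, 50 °C) would give (2S)-2-{[tert-butyl(dimethyl)silyl]oxy}-2-{(2E,6E,9E)-8-hydroxy-3,7,11-trimethyl-11-[(triethylsilyl)oxy]dodeca-2,6,9-trien-1-yl}-4-methyl-1-benzofuran-3(2H)-one F5. MnO2 (CH2Cl2, rt) would then oxidise the doubly allylic alcohol to the dienone, coming back to the route at 19.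

Step 12. Cleavage of the hindered tertiary TBS ketal may be slow, and forcing it may open the hemiketal to the achiral α-diketone and erode the configuration. The fallback sets out from 5 and replaces fluoride cleavage by acid-catalysed methanolysis of a more labile silyl ketal. TESOTf/Et3N would give triethyl{[2-(3,3-dichloroprop-2-en-1-yl)-4-methyl-1-benzofuran-3-yl]oxy}silane F6. The oxidation of step 5 would give (2S)-2-(3,3-dichloroprop-2-en-1-yl)-4-methyl-2-[(triethylsilyl)oxy]-1-benzofuran-3(2H)-one F7. The coupling of step 11 with 16 would give (2S)-4-methyl-2-[(triethylsilyl)oxy]-2-{(2E,6E,9E)-3,7,11-trimethyl-8-oxo-11-[(triethylsilyl)oxy]dodeca-2,6,9-trien-1-yl}-1-benzofuran-3(2H)-one F8. Both TES groups would be removed with PPTS in MeOH/CH2Cl2 at 0 °C, which never forms an alkoxide, coming back to the route at 20.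

Further compounds
F1 | step 5 | racemic 2-{[tert-butyl(dimethyl)silyl]oxy}-2-(3,3-dichloroprop-2-en-1-yl)-4-methyl-1-benzofuran-3(2H)-one | ClC(Cl)=CCC1(O[Si](C)(C)C(C)(C)C)Oc2cccc(C)c2C1=O
F2 | step 11 | (3E,6E)-9-iodo-2,6-dimethyl-2-[(triethylsilyl)oxy]nona-3,6-dien-5-ol (C5 epimers) | ICC/C=C(\C)C(O)/C=C/C(C)(C)O[Si](CC)(CC)CC
F3 | step 11 | dilithium alkoxide B-methoxy-9-BBN borinate of the (3E,6E)-5-hydroxy-4,8-dimethyl-8-[(triethylsilyl)oxy]nona-3,6-dien-1-yl chain | [Li+].[Li+].CO[B-]1(CC/C=C(\C)C([O-])/C=C/C(C)(C)O[Si](CC)(CC)CC)C2CCCC1CCC2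
F4 | step 11 | (2S)-2-{[tert-butyl(dimethyl)silyl]oxy}-2-{(2Z,6E,9E)-3-chloro-8-hydroxy-7,11-dimethyl-11-[(triethylsilyl)oxy]dodeca-2,6,9-trien-1-yl}-4-methyl-1-benzofuran-3(2H)-one (C8′ epimers) | Cl/C(=C\C[C@@]1(O[Si](C)(C)C(C)(C)C)Oc2cccc(C)c2C1=O)CC/C=C(\C)C(O)/C=C/C(C)(C)O[Si](CC)(CC)CC
F5 | step 11 | (2S)-2-{[tert-butyl(dimethyl)silyl]oxy}-2-{(2E,6E,9E)-8-hydroxy-3,7,11-trimethyl-11-[(triethylsilyl)oxy]dodeca-2,6,9-trien-1-yl}-4-methyl-1-benzofuran-3(2H)-one (C8′ epimers) | C/C(=C\C[C@@]1(O[Si](C)(C)C(C)(C)C)Oc2cccc(C)c2C1=O)CC/C=C(\C)C(O)/C=C/C(C)(C)O[Si](CC)(CC)CC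
F6 | step 12 | triethyl{[2-(3,3-dichloroprop-2-en-1-yl)-4-methyl-1-benzofuran-3-yl]oxy}silane | Cc1cccc2oc(CC=C(Cl)Cl)c(O[Si](CC)(CC)CC)c12
F7 | step 12 | (2S)-2-(3,3-dichloroprop-2-en-1-yl)-4-methyl-2-[(triethylsilyl)oxy]-1-benzofuran-3(2H)-one | ClC(Cl)=CC[C@@]1(O[Si](CC)(CC)CC)Oc2cccc(C)c2C1=O
F8 | step 12 | (2S)-4-methyl-2-[(triethylsilyl)oxy]-2-{(2E,6E,9E)-3,7,11-trimethyl-8-oxo-11-[(triethylsilyl)oxy]dodeca-2,6,9-trien-1-yl}-1-benzofuran-3(2H)-one | C/C(=C\C[C@@]1(O[Si](CC)(CC)CC)Oc2cccc(C)c2C1=O)CC/C=C(\C)C(=O)/C=C/C(C)(C)O[Si](CC)(CC)CC
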